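The route rests on cutting the oxolane ring at O1–C2 and at C2–CH2. The feature exploited is C2 of the oxolane, a fully substituted ether carbon whose side-chain CH2 stands trans to the γ-lactone ring on C5, the signature of an allyl group that has moved from the ring oxygen to carbon. In one operation a copper carbenoid is captured by an allyl ether oxygen and the oxonium ylide rearranges by [2,3]-shift, which closes the oxolane (as its 3-ketone), forms both bonds and sets C2. The precursor is a γ-lactone carrying a 1-allyloxy-4-diazo-3-oxopentyl chain, its two stereocentres fixed earlier by Shi epoxidation and invertive lactonisation of an E-alkene.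

Key step: step 9

Remark: the primary oxygen is carried as a TBS ether (aldehyde 1 is taken as purchasable) because the allyl ether is installed under Brønsted-acid catalysis, which keeps the hydroxy lactone away from alkoxide conditions but would endanger a p-methoxybenzyl ether. Every carbon-donating partner is a numbered reactant, so the line "Reagents that add atoms" lists unnumbered reagents only.

Step 1
Reactants: 1 3-[(tert-butyldimethylsilyl)oxy]propanal; 2 isopropenylmagnesium bromide
Product: 3 rac-5-[(tert-butyldimethylsilyl)oxy]-2-methylpent-1-en-3-ol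
Conditions: THF, −78 → 0 °C; aq. NH4Cl
Reagents that add atoms: none
Why: Grignard 1,2-addition of the alkenylmagnesium reagent to the aldehyde should give the allylic alcohol; the carbinol centre is left racemic because the next step erases it.

Step 2
Reactants: 3 rac-5-[(tert-butyldimethylsilyl)oxy]-2-methylpent-1-en-3-ol; 4 triethyl orthoacetate
Product: 6 ethyl (4E)-7-[(tert-butyldimethylsilyl)oxy]-4-methylhept-4-enoate, via ketene acetal 5 (not isolated)
Conditions: 4 (excess), EtCO2H (cat.), 140 °C, EtOH distilled off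
Reagents that add atoms: none
Why: Johnson–Claisen rearrangement: acid-catalysed exchange gives ketene acetal 5, whose chair [3,3] transition state keeps the silyloxyethyl chain equatorial and should deliver the E-trisubstituted alkene.

Step 3
Reactants: 6 ethyl (4E)-7-[(tert-butyldimethylsilyl)oxy]-4-methylhept-4-enoate
Product: 7 ethyl 3-[(2R,3R)-3-{2-[(tert-butyldimethylsilyl)oxy]ethyl}-2-methyloxiran-2-yl]propanoate
Conditions: D-fructose-derived Shi ketone (0.3 equiv), Oxone, K2CO3, Bu4NHSO4, MeCN/DMM/aq. Na2B4O7 buffer (pH 10.5), 0 °C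
Reagents that add atoms: potassium peroxymonosulfate (active component of Oxone), [K+].[O-]S(=O)(=O)OO
Why: Shi asymmetric epoxidation: the chiral dioxirane attacks E-trisubstituted alkenes through a spiro transition state and should give the (R,R)-epoxide, which fixes both future stereocentres; ester and silyl ether are inert at this pH.

Step 4
Reactants: 7 ethyl 3-[(2R,3R)-3-{2-[(tert-butyldimethylsilyl)oxy]ethyl}-2-methyloxiran-2-yl]propanoate
Product: 9 (5S)-5-[(1R)-3-[(tert-butyldimethylsilyl)oxy]-1-hydroxypropyl]-5-methyloxolan-2-one, via epoxy acid 8 (not isolated)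
Conditions: LiOH, THF/H2O, 0 °C → rt; then 1 M KHSO4 to pH 3, rt
Reagents that add atoms: lithium hydroxide, [Li+].[OH-]
Why: Ester saponification followed by acid-triggered epoxy-acid lactonisation: the carboxyl group opens the epoxide 5-exo at the tertiary carbon with inversion, so (R,R)-8 should give the (S)-lactone carbon while the (R)-carbinol carbon is untouched.

Step 5
Reactants: 9 (5S)-5-[(1R)-3-[(tert-butyldimethylsilyl)oxy]-1-hydroxypropyl]-5-methyloxolan-2-one; 10 allyl 2,2,2-trichloroacetimidate
Product: 11 (5S)-5-[(1R)-3-[(tert-butyldimethylsilyl)oxy]-1-(prop-2-en-1-yloxy)propyl]-5-methyloxolan-2-one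
Conditions: TfOH (5 mol%), CH2Cl2/cyclohexane, 0 °C → rt
Reagents that add atoms: none
Why: Acid-catalysed trichloroacetimidate O-alkylation allylates the hindered secondary alcohol without forming an alkoxide (no translactonisation) and with retention, since the carbinol C–O bond is not broken.

Step 6
Reactants: 11 (5S)-5-[(1R)-3-[(tert-butyldimethylsilyl)oxy]-1-(prop-2-en-1-yloxy)propyl]-5-methyloxolan-2-one
Product: 12 (5S)-5-[(1R)-3-hydroxy-1-(prop-2-en-1-yloxy)propyl]-5-methyloxolan-2-one
Conditions: HF·pyridine, THF/pyridine, 0 °C → rt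
Reagents that add atoms: none
Why: Fluoride-mediated desilylation under mildly acidic conditions should free the primary alcohol and leave lactone and allyl ether intact.

Step 7
Reactants: 12 (5S)-5-[(1R)-3-hydroxy-1-(prop-2-en-1-yloxy)propyl]-5-methyloxolan-2-one
Product: 14 (3R)-3-[(2S)-2-methyl-5-oxooxolan-2-yl]-3-(prop-2-en-1-yloxy)propanoic acid, via aldehyde 13 (not isolated)
Conditions: TEMPO (20 mol%), PhI(OAc)2 (2.2 equiv), MeCN/H2O 1:1, rt
Reagents that add atoms: water, O
Why: Oxoammonium (TEMPO) oxidation in wet acetonitrile should take the primary alcohol through aldehyde 13 to the acid without touching the alkene or the β-alkoxy stereocentre.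

Step 8
Reactants: 14 (3R)-3-[(2S)-2-methyl-5-oxooxolan-2-yl]-3-(prop-2-en-1-yloxy)propanoic acid; 15 N-ethyl-N-nitrosourea
Product: 18 (5S)-5-[(1R)-4-diazo-3-oxo-1-(prop-2-en-1-yloxy)pentyl]-5-methyloxolan-2-one, via acid chloride 16 (not isolated), via diazoethane 17 (not isolated)
Conditions: (COCl)2, DMF (cat.), CH2Cl2, 0 °C → rt, evaporate; then 17 (3 equiv, from 15, aq. KOH/Et2O, −10 °C, dried over KOH), Et2O, −10 → 0 °C
Reagents that add atoms: none
Why: Arndt–Eistert-type acylation of a diazoalkane: acid chloride 16 acylates diazoethane 17 at carbon, and the excess diazoalkane removes HCl, so the α-methyl diazoketone should form with both stereocentres unchanged.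

Step 9
Reactants: 18 (5S)-5-[(1R)-4-diazo-3-oxo-1-(prop-2-en-1-yloxy)pentyl]-5-methyloxolan-2-one
Product: 21 (2S,5R)-2-methyl-5-[(2S)-2-methyl-5-oxooxolan-2-yl]-2-(prop-2-en-1-yl)oxolan-3-one, via copper carbenoid 19 (not isolated), via oxonium ylide 20 (not isolated)
Conditions: Cu(acac)2 (10 mol%), THF, reflux, 18 added over 2 h
Reagents that add atoms: none
Why: Copper decomposes 18 with loss of N2 to the electrophilic carbenoid 19, a lone pair of the allyl ether oxygen three atoms away traps it as the cyclic oxonium ylide 20, and the allyl group then moves from oxygen to the ylide carbon through a suprafacial five-centre [2,3]-sigmatropic transition state with allylic transposition. The closest known reaction type is the copper-catalysed oxonium ylide formation/[2,3]-rearrangement of allyl ethers of diazoketones to 2,5-trans-oxolan-3-ones, applied here to a diazoketone with a methyl group on the diazo carbon. The oxolane closes by five-membered (5-exo-type) attack of the ether oxygen on the carbenoid carbon, which forms O1–C2, and the shift then forms C2–CH2. The one new stereocentre, C2, is controlled by C5: the ylide carbon is a planar enolate, the allyl group on the pyramidal oxonium oxygen lies anti to the lactone substituent on C5 and is delivered to the same face of C2, so CH2 should end trans and CH3 cis to the lactone. The step needs ylide formation to outrun 1,2-hydride shift from the methyl group and C–H insertion; the five-membered proximity of the ether oxygen, copper in place of rhodium and slow addition secure this, and the lactone oxygens are less nucleophilic and would need six- or eight-membered ylides.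

Step 10
Reactants: 21 (2S,5R)-2-methyl-5-[(2S)-2-methyl-5-oxooxolan-2-yl]-2-(prop-2-en-1-yl)oxolan-3-one
Product: 22 (5S)-5-[(2R,5S)-4-hydroxy-5-methyl-5-(prop-2-en-1-yl)oxolan-2-yl]-5-methyloxolan-2-one (mixture of C4 epimers)
Conditions: NaBH4, MeOH, −20 °C
Reagents that add atoms: none
Why: Borohydride carbonyl reduction is far faster for the ring ketone than for the γ-lactone at low temperature; the configuration of the new carbinol does not matter because step 12 removes it.

Step 11
Reactants: 22 (5S)-5-[(2R,5S)-4-hydroxy-5-methyl-5-(prop-2-en-1-yl)oxolan-2-yl]-5-methyloxolan-2-one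
Product: 23 O-[(2S,5R)-2-methyl-5-[(2S)-2-methyl-5-oxooxolan-2-yl]-2-(prop-2-en-1-yl)oxolan-3-yl] 1H-imidazole-1-carbothioate (mixture of C3 epimers)
Conditions: 1,1'-thiocarbonyldiimidazole, DMAP (cat.), ClCH2CH2Cl, 70 °C
Reagents that add atoms: 1,1'-thiocarbonyldiimidazole, S=C(n1ccnc1)n1ccnc1
Why: Thioacylation of the secondary alcohol under neutral conditions should give the thiocarbonyl derivative needed for radical deoxygenation without exposing the lactone to base.

Step 12
Reactants: 23 O-[(2S,5R)-2-methyl-5-[(2S)-2-methyl-5-oxooxolan-2-yl]-2-(prop-2-en-1-yl)oxolan-3-yl] 1H-imidazole-1-carbothioate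
Product: 24 (5S)-5-methyl-5-[(2R,5R)-5-methyl-5-(prop-2-en-1-yl)oxolan-2-yl]oxolan-2-one
Conditions: Bu3SnH, AIBN (cat.), toluene, 100 °C
Reagents that add atoms: none
Why: Barton–McCombie radical-chain deoxygenation should replace the C–O bond at the former ketone carbon by C–H; closure onto the allyl group would be 4-exo or 5-endo and is not competitive, and the ring stereocentres are not involved.

Step 13
Reactants: 24 (5S)-5-methyl-5-[(2R,5R)-5-methyl-5-(prop-2-en-1-yl)oxolan-2-yl]oxolan-2-one
Product: 26 2-[(2R,5R)-2-methyl-5-[(2S)-2-methyl-5-oxooxolan-2-yl]oxolan-2-yl]acetaldehyde, via ozonide 25 (not isolated)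
Conditions: O3, CH2Cl2, −78 °C; then PPh3, −78 °C → rt
Reagents that add atoms: ozone, [O-][O+]=O
Why: Ozonolysis of the only alkene with reductive work-up of ozonide 25 should give the aldehyde; lactone and ether are inert to ozone.

Step 14
Reactants: 27 furan-3-carbaldehyde (3-furaldehyde); 28 (triphenylphosphoranylidene)acetaldehyde
Product: 29 (2E)-3-(furan-3-yl)prop-2-enal
Conditions: toluene, 80 °C
Reagents that add atoms: none
Why: Wittig olefination with a stabilised formyl ylide should give the E-enal in a single two-carbon homologation.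

Step 15
Reactants: 29 (2E)-3-(furan-3-yl)prop-2-enal
Product: 30 3-(furan-3-yl)propanal
Conditions: Hantzsch ester (1.1 equiv), Bn2NH2+ CF3CO2− (5 mol%), THF, rt
Reagents that add atoms: none
Why: Iminium-catalysed transfer hydrogenation with a Hantzsch ester reduces only the conjugated C=C of an enal and should leave aldehyde and furan untouched.

Step 16
Reactants: 30 3-(furan-3-yl)propanal; 31 ethyl 2-(triphenylphosphoranylidene)propanoate
Product: 32 ethyl (2E)-5-(furan-3-yl)-2-methylpent-2-enoate
Conditions: CH2Cl2, rt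
Reagents that add atoms: none
Why: Wittig olefination with a stabilised α-methyl ylide gives E-trisubstituted enoates selectively, which sets the side-chain alkene geometry.

Step 17
Reactants: 32 ethyl (2E)-5-(furan-3-yl)-2-methylpent-2-enoate
Product: 33 (2E)-5-(furan-3-yl)-2-methylpent-2-en-1-ol
Conditions: DIBAL-H (2.2 equiv), CH2Cl2, −78 °C; Rochelle salt
Reagents that add atoms: none
Why: Hydride (DIBAL-H) 1,2-reduction of the conjugated ester should give the allylic alcohol without touching the alkene or the furan.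

Step 18
Reactants: 33 (2E)-5-(furan-3-yl)-2-methylpent-2-en-1-ol
Product: 35 3-[(3E)-5-chloro-4-methylpent-3-en-1-yl]furan, via mesylate 34 (not isolated)
Conditions: MsCl, 2,4,6-collidine, LiCl, DMF, 0 °C
Reagents that add atoms: lithium chloride, [Li+].[Cl-]
Why: In situ mesylation and SN2 displacement by chloride at the primary allylic carbon should give the chloride without allylic transposition or loss of E geometry.

Step 19
Reactants: 35 3-[(3E)-5-chloro-4-methylpent-3-en-1-yl]furan; 26 2-[(2R,5R)-2-methyl-5-[(2S)-2-methyl-5-oxooxolan-2-yl]oxolan-2-yl]acetaldehyde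
Product: 37 (5S)-5-[(2R,5R)-5-[(4E)-7-(furan-3-yl)-2-hydroxy-4-methylhept-4-en-1-yl]-5-methyloxolan-2-yl]-5-methyloxolan-2-one (mixture of carbinol epimers), via allylbarium chloride 36 (not isolated)
Conditions: BaI2, Li (2 equiv), biphenyl, THF, rt; 35, −78 °C; then 26, THF, −78 °C; aq. NH4Cl
Reagents that add atoms: none
Why: α-Selective allylbarium addition to an aldehyde: the allylic barium reagent forms at −78 °C without allylic or E/Z scrambling and adds through its CH2 terminus, so the linear homoallylic alcohol with the E-alkene should result; the aldehyde reacts much faster than the γ-lactone, and the new carbinol is oxidised in the next step.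

Step 20
Reactants: 37 (5S)-5-[(2R,5R)-5-[(4E)-7-(furan-3-yl)-2-hydroxy-4-methylhept-4-en-1-yl]-5-methyloxolan-2-yl]-5-methyloxolan-2-one
Product: 38 (5S)-5-[(2R,5R)-5-[(4E)-7-(furan-3-yl)-4-methyl-2-oxohept-4-en-1-yl]-5-methyloxolan-2-yl]-5-methyloxolan-2-one
Conditions: Dess–Martin periodinane, NaHCO3, CH2Cl2, 0 °C → rt
Reagents that add atoms: none
Why: Dess–Martin oxidation under bicarbonate buffering should convert the secondary alcohol into the ketone under near-neutral conditions that do not move the β,γ-double bond into conjugation or affect the furan.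

Compound list
1 | 3-[(tert-butyldimethylsilyl)oxy]propanal | O=CCCO[Si](C)(C)C(C)(C)C | starting material
2 | isopropenylmagnesium bromide | C=C(C)[Mg]Br | starting material
3 | rac-5-[(tert-butyldimethylsilyl)oxy]-2-methylpent-1-en-3-ol | C=C(C)C(O)CCO[Si](C)(C)C(C)(C)C | intermediate
4 | triethyl orthoacetate | CCOC(C)(OCC)OCC | starting material
5 | ketene acetal: rac-5-[(tert-butyldimethylsilyl)oxy]-3-[(1-ethoxyethenyl)oxy]-2-methylpent-1-ene | C=C(OCC)OC(CCO[Si](C)(C)C(C)(C)C)C(C)=C | intermediate (not isolated)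
6 | ethyl (4E)-7-[(tert-butyldimethylsilyl)oxy]-4-methylhept-4-enoate | CCOC(=O)CC/C(C)=C/CCO[Si](C)(C)C(C)(C)C | intermediate
7 | ethyl 3-[(2R,3R)-3-{2-[(tert-butyldimethylsilyl)oxy]ethyl}-2-methyloxiran-2-yl]propanoate | CCOC(=O)CC[C@@]1(C)O[C@@H]1CCO[Si](C)(C)C(C)(C)C | intermediate
8 | epoxy acid: 3-[(2R,3R)-3-{2-[(tert-butyldimethylsilyl)oxy]ethyl}-2-methyloxiran-2-yl]propanoic acid | OC(=O)CC[C@@]1(C)O[C@@H]1CCO[Si](C)(C)C(C)(C)C | intermediate (not isolated)
9 | (5S)-5-[(1R)-3-[(tert-butyldimethylsilyl)oxy]-1-hydroxypropyl]-5-methyloxolan-2-one | CC(C)(C)[Si](C)(C)OCC[C@@H](O)[C@]1(C)CCC(=O)O1 | intermediate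
10 | allyl 2,2,2-trichloroacetimidate | C=CCOC(=N)C(Cl)(Cl)Cl | starting material
11 | (5S)-5-[(1R)-3-[(tert-butyldimethylsilyl)oxy]-1-(prop-2-en-1-yloxy)propyl]-5-methyloxolan-2-one | CC(C)(C)[Si](C)(C)OCC[C@@H](OCC=C)[C@]1(C)CCC(=O)O1 | intermediate
12 | (5S)-5-[(1R)-3-hydroxy-1-(prop-2-en-1-yloxy)propyl]-5-methyloxolan-2-one | OCC[C@@H](OCC=C)[C@]1(C)CCC(=O)O1 | intermediate
13 | aldehyde: (3R)-3-[(2S)-2-methyl-5-oxooxolan-2-yl]-3-(prop-2-en-1-yloxy)propanal | O=CC[C@@H](OCC=C)[C@]1(C)CCC(=O)O1 | intermediate (not isolated)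
14 | (3R)-3-[(2S)-2-methyl-5-oxooxolan-2-yl]-3-(prop-2-en-1-yloxy)propanoic acid | OC(=O)C[C@@H](OCC=C)[C@]1(C)CCC(=O)O1 | intermediate
15 | N-ethyl-N-nitrosourea | CCN(N=O)C(N)=O | starting material
16 | acid chloride: (3R)-3-[(2S)-2-methyl-5-oxooxolan-2-yl]-3-(prop-2-en-1-yloxy)propanoyl chloride | ClC(=O)C[C@@H](OCC=C)[C@]1(C)CCC(=O)O1 | intermediate (not isolated)
17 | diazoethane | CC=[N+]=[N-] | intermediate (not isolated)
18 | (5S)-5-[(1R)-4-diazo-3-oxo-1-(prop-2-en-1-yloxy)pentyl]-5-methyloxolan-2-one | CC(=[N+]=[N-])C(=O)C[C@@H](OCC=C)[C@]1(C)CCC(=O)O1 | intermediate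
19 | copper carbenoid of 18 (ancillary ligands on copper omitted) | CC(=[Cu])C(=O)C[C@@H](OCC=C)[C@]1(C)CCC(=O)O1 | intermediate (not isolated)
20 | oxonium ylide: (5R)-2-methyl-5-[(2S)-2-methyl-5-oxooxolan-2-yl]-3-oxo-1-(prop-2-en-1-yl)oxolan-1-ium-2-ide | C=CC[O+]1[C-](C)C(=O)C[C@@H]1[C@]2(C)CCC(=O)O2 | intermediate (not isolated)
21 | (2S,5R)-2-methyl-5-[(2S)-2-methyl-5-oxooxolan-2-yl]-2-(prop-2-en-1-yl)oxolan-3-one | C=CC[C@@]1(C)C(=O)C[C@H]([C@]2(C)CCC(=O)O2)O1 | intermediate
22 | (5S)-5-[(2R,5S)-4-hydroxy-5-methyl-5-(prop-2-en-1-yl)oxolan-2-yl]-5-methyloxolan-2-one (C4 epimers) | C=CC[C@@]1(C)C(O)C[C@H]([C@]2(C)CCC(=O)O2)O1 | intermediate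
23 | O-[(2S,5R)-2-methyl-5-[(2S)-2-methyl-5-oxooxolan-2-yl]-2-(prop-2-en-1-yl)oxolan-3-yl] 1H-imidazole-1-carbothioate (C3 epimers) | C=CC[C@@]1(C)C(OC(=S)n3ccnc3)C[C@H]([C@]2(C)CCC(=O)O2)O1 | intermediate
24 | (5S)-5-methyl-5-[(2R,5R)-5-methyl-5-(prop-2-en-1-yl)oxolan-2-yl]oxolan-2-one | C=CC[C@@]1(C)CC[C@H]([C@]2(C)CCC(=O)O2)O1 | intermediate
25 | ozonide: (5S)-5-methyl-5-[(2R,5R)-5-methyl-5-(1,2,4-trioxolan-3-ylmethyl)oxolan-2-yl]oxolan-2-one | O1OCOC1C[C@@]2(C)CC[C@H]([C@]3(C)CCC(=O)O3)O2 | intermediate (not isolated)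
26 | 2-[(2R,5R)-2-methyl-5-[(2S)-2-methyl-5-oxooxolan-2-yl]oxolan-2-yl]acetaldehyde | O=CC[C@@]1(C)CC[C@H]([C@]2(C)CCC(=O)O2)O1 | intermediate
27 | furan-3-carbaldehyde | O=Cc1ccoc1 | starting material
28 | (triphenylphosphoranylidene)acetaldehyde | O=CC=P(c1ccccc1)(c1ccccc1)c1ccccc1 | starting material
29 | (2E)-3-(furan-3-yl)prop-2-enal | O=C/C=C/c1ccoc1 | intermediate
30 | 3-(furan-3-yl)propanal | O=CCCc1ccoc1 | intermediate
31 | ethyl 2-(triphenylphosphoranylidene)propanoate | CCOC(=O)C(C)=P(c1ccccc1)(c1ccccc1)c1ccccc1 | starting material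
32 | ethyl (2E)-5-(furan-3-yl)-2-methylpent-2-enoate | CCOC(=O)/C(C)=C/CCc1ccoc1 | intermediate
33 | (2E)-5-(furan-3-yl)-2-methylpent-2-en-1-ol | OC/C(C)=C/CCc1ccoc1 | intermediate
34 | mesylate: (2E)-5-(furan-3-yl)-2-methylpent-2-en-1-yl methanesulfonate | CS(=O)(=O)OC/C(C)=C/CCc1ccoc1 | intermediate (not isolated)
35 | 3-[(3E)-5-chloro-4-methylpent-3-en-1-yl]furan | ClC/C(C)=C/CCc1ccoc1 | intermediate
36 | allylbarium chloride: [(2E)-5-(furan-3-yl)-2-methylpent-2-en-1-yl]barium chloride | Cl[Ba]C/C(C)=C/CCc1ccoc1 | intermediate (not isolated)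
37 | (5S)-5-[(2R,5R)-5-[(4E)-7-(furan-3-yl)-2-hydroxy-4-methylhept-4-en-1-yl]-5-methyloxolan-2-yl]-5-methyloxolan-2-one (carbinol epimers) | C/C(=C\CCc1ccoc1)CC(O)C[C@@]1(C)CC[C@H]([C@]2(C)CCC(=O)O2)O1 | intermediate
38 | (5S)-5-[(2R,5R)-5-[(4E)-7-(furan-3-yl)-4-methyl-2-oxohept-4-en-1-yl]-5-methyloxolan-2-yl]-5-methyloxolan-2-one | C/C(=C\CCc1ccoc1)CC(=O)C[C@@]1(C)CC[C@H]([C@]2(C)CCC(=O)O2)O1 | target

Total step count: 20 (main line steps 1–13, 19 and 20; side chain steps 14–18).
Longest linear sequence: 15 steps (1–13, 19, 20).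

Steps most likely to fail

Step 9. A 1,2-hydride shift from the methyl group of the carbenoid, leading to an enone, may outrun capture by the ether oxygen, and the allyl group may be delivered with poor facial selectivity. The fallback builds C2 by allylation of a cyclic oxocarbenium ion instead of by a carbenoid; it sets out from 2 and 4 and comes back to the route at 24. Commercial pent-4-enal and 2 should give 2-methylhepta-1,6-dien-3-ol F1. Johnson–Claisen rearrangement with 4 should give ethyl (4E)-4-methylnona-4,8-dienoate F2. Shi epoxidation with the same ketone, which does not touch the terminal alkene, should give ethyl 3-[(2R,3R)-3-(but-3-en-1-yl)-2-methyloxiran-2-yl]propanoate F3. Lithium hydroxide followed by acidification should give (5S)-5-[(1R)-1-hydroxypent-4-en-1-yl]-5-methyloxolan-2-one F4. Tsuji–Wacker oxidation (PdCl2, CuCl, O2, DMF/H2O) should give the methyl ketone in its cyclic hemiketal form, (5S)-5-[(2R)-5-hydroxy-5-methyloxolan-2-yl]-5-methyloxolan-2-one F5. Allyltrimethylsilane with BF3·OEt2 at −78 °C should then add to the 2-methyl oxocarbenium ion to give 24. Attack anti to the lactone substituent is expected to be favoured only modestly, so the C2 epimer would have to be removed by chromatography. This weaker stereocontrol is why it is the fallback, although it bypasses steps 5–12.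

Step 19. The allylmetal may attack through its γ-carbon to give the branched alcohol, may lose E geometry or undergo Wurtz coupling during metalation, or may add to or enolise the lactone. The fallback replaces the barium reagent by a sulfonyl-stabilised allyl anion; it sets out from 35 and 26 and comes back at 38. Chloride 35 and sodium benzenesulfinate (DMF, rt) should give 3-[(3E)-5-(benzenesulfonyl)-4-methylpent-3-en-1-yl]furan F6. Its lithio derivative (n-BuLi, THF, −78 °C) should add to 26 through the sulfonyl-bearing carbon to give (5S)-5-[(2R,5R)-5-[(4E)-3-(benzenesulfonyl)-7-(furan-3-yl)-2-hydroxy-4-methylhept-4-en-1-yl]-5-methyloxolan-2-yl]-5-methyloxolan-2-one F7. Dess–Martin oxidation should give (5S)-5-[(2R,5R)-5-[(4E)-3-(benzenesulfonyl)-7-(furan-3-yl)-4-methyl-2-oxohept-4-en-1-yl]-5-methyloxolan-2-yl]-5-methyloxolan-2-one F8. Reductive desulfonylation with SmI2 (THF/MeOH, −78 °C) should give 38 directly, kinetic α-protonation keeping the alkene in the β,γ-position.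

Step 8. The basic diazoalkane may dehydrochlorinate acid chloride 16 to a ketene, allyl alcohol may be lost by β-elimination, or the product may be captured by HCl if the diazoalkane runs short. The fallback introduces the diazo group by diazo transfer instead of by acylation; it sets out from 12 and comes back at 18. Dess–Martin oxidation of 12 should give aldehyde 13, here isolated. Ethylmagnesium bromide (THF, −78 °C) should give (5S)-5-[(1R)-3-hydroxy-1-(prop-2-en-1-yloxy)pentyl]-5-methyloxolan-2-one F9. Dess–Martin oxidation should give (5S)-5-methyl-5-[(1R)-3-oxo-1-(prop-2-en-1-yloxy)pentyl]oxolan-2-one F10. Kinetic enolisation on the unhindered ethyl side (LiHMDS, THF, −78 °C) and trapping with 2,2,2-trifluoroethyl trifluoroacetate should give (5S)-5-methyl-5-[(1R)-6,6,6-trifluoro-4-methyl-3,5-dioxo-1-(prop-2-en-1-yloxy)hexyl]oxolan-2-one F11. Detrifluoroacetylative diazo transfer (MsN3, Et3N, MeCN/H2O) should give 18.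

Further compounds
F1 | step 9 | 2-methylhepta-1,6-dien-3-ol (racemic) | C=CCCC(O)C(C)=C
F2 | step 9 | ethyl (4E)-4-methylnona-4,8-dienoate | CCOC(=O)CC/C(C)=C/CCC=C
F3 | step 9 | ethyl 3-[(2R,3R)-3-(but-3-en-1-yl)-2-methyloxiran-2-yl]propanoate | CCOC(=O)CC[C@@]1(C)O[C@@H]1CCC=C
F4 | step 9 | (5S)-5-[(1R)-1-hydroxypent-4-en-1-yl]-5-methyloxolan-2-one | C=CCC[C@@H](O)[C@]1(C)CCC(=O)O1
F5 | step 9 | (5S)-5-[(2R)-5-hydroxy-5-methyloxolan-2-yl]-5-methyloxolan-2-one (anomers) | CC1(O)CC[C@H]([C@]2(C)CCC(=O)O2)O1
F6 | step 19 | 3-[(3E)-5-(benzenesulfonyl)-4-methylpent-3-en-1-yl]furan | O=S(=O)(C/C(C)=C/CCc1ccoc1)c1ccccc1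
F7 | step 19 | (5S)-5-[(2R,5R)-5-[(4E)-3-(benzenesulfonyl)-7-(furan-3-yl)-2-hydroxy-4-methylhept-4-en-1-yl]-5-methyloxolan-2-yl]-5-methyloxolan-2-one (diastereomers) | O=S(=O)(c1ccccc1)C(C(O)C[C@@]1(C)CC[C@H]([C@]2(C)CCC(=O)O2)O1)/C(C)=C/CCc1ccoc1
F8 | step 19 | (5S)-5-[(2R,5R)-5-[(4E)-3-(benzenesulfonyl)-7-(furan-3-yl)-4-methyl-2-oxohept-4-en-1-yl]-5-methyloxolan-2-yl]-5-methyloxolan-2-one (sulfone epimers) | O=S(=O)(c1ccccc1)C(C(=O)C[C@@]1(C)CC[C@H]([C@]2(C)CCC(=O)O2)O1)/C(C)=C/CCc1ccoc1
F9 | step 8 | (5S)-5-[(1R)-3-hydroxy-1-(prop-2-en-1-yloxy)pentyl]-5-methyloxolan-2-one (C3 epimers) | CCC(O)C[C@@H](OCC=C)[C@]1(C)CCC(=O)O1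
F10 | step 8 | (5S)-5-methyl-5-[(1R)-3-oxo-1-(prop-2-en-1-yloxy)pentyl]oxolan-2-one | CCC(=O)C[C@@H](OCC=C)[C@]1(C)CCC(=O)O1
F11 | step 8 | (5S)-5-methyl-5-[(1R)-6,6,6-trifluoro-4-methyl-3,5-dioxo-1-(prop-2-en-1-yloxy)hexyl]oxolan-2-one | CC(C(=O)C(F)(F)F)C(=O)C[C@@H](OCC=C)[C@]1(C)CCC(=O)O1
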